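**Plan**

- Numbering: C7 is the acetoxy-bearing benzylic carbon, C8 the aryloxy-bearing carbon, C9 the methyl; ring A is the 2,6-dimethoxy-4-(E)-propenylphenoxy ring, ring B the 3,4,5-trimethoxyphenyl ring.
- Cuts, in retrosynthetic order: acetyl–O7; O–C7 traced back to B–C7; C7–C8 together with C7–ring B; C8–O(ring A); C8–C9.
- Enabling feature: C7 is bonded to C8, to ring B and to oxygen; a carbon on boron that gains two carbon substituents through two consecutive 1,2-migrations and then trades boron for oxygen ends with exactly this substitution.
- Forward: no ring is formed; the chain grows C9 → C8 → C7 on one boron atom (methylboronic ester, CHBr insertion, aryloxide for bromide, CHCl insertion with arylation in one flask, C–B oxidation, acetylation).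
- Stereochemistry: the (S,S)-1,2-dicyclohexylethane-1,2-diol on boron decides which halide leaves in both insertions; C8 is inverted by the aryloxide, C7 is inverted by the aryl shift and retained in the oxidation, giving threo (7R,8R); the E alkene is bought in.

Key step: step 5

Remark: commercial 2,6-dimethoxy-4-(prop-1-enyl)phenol is assumed to be the E isomer or to be brought to it by recrystallisation. The descriptor at C8 changes from (1S) in the aryloxyethyl boronic ester to (R) once C7 is attached, only because C7 outranks the methyl group where boron did not; no bond at C8 is touched.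

**Route**

Step 1
Reactants: 1 methylboronic acid; 2 (1S,2S)-1,2-dicyclohexylethane-1,2-diol
Product: 3 (4S,5S)-4,5-dicyclohexyl-2-methyl-1,3,2-dioxaborolane
Conditions: MgSO4, Et2O, rt
Reagents that add atoms: none
Why: Condensation of a boronic acid with a 1,2-diol (boronic ester formation) is driven to completion by the drying agent and should give the robust cyclic ester without touching the two diol stereocentres, which are the only source of chirality in the route.

Step 2
Reactants: 3 (4S,5S)-4,5-dicyclohexyl-2-methyl-1,3,2-dioxaborolane; 4 dibromomethane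
Product: 6 (4S,5S)-2-[(1R)-1-bromoethyl]-4,5-dicyclohexyl-1,3,2-dioxaborolane, via dibromomethyllithium 5 (not isolated)
Conditions: 3 and 4 (1.5 equiv), THF, −78 °C; add LiN(iPr)2 (1.2 equiv); ZnCl2 (2.0 equiv), −78 °C to rt; aq NH4Cl work-up
Reagents that add atoms: none
Why: Matteson homologation with the carbenoid made in the presence of the ester: 5 is captured by boron as it forms, and on warming with ZnCl2 the methyl group shifts from boron to carbon while the bromide singled out by the (S,S)-diol leaves, which should set C8 as the (1R)-bromide with high diastereoselection, ZnCl2 also binding the free halide that would otherwise epimerise the product.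

Step 3
Reactants: 6 (4S,5S)-2-[(1R)-1-bromoethyl]-4,5-dicyclohexyl-1,3,2-dioxaborolane; 7 (E)-2,6-dimethoxy-4-(prop-1-enyl)phenol
Product: 9 (4S,5S)-4,5-dicyclohexyl-2-[(1S)-1-[2,6-dimethoxy-4-((E)-prop-1-enyl)phenoxy]ethyl]-1,3,2-dioxaborolane, via sodium aryloxide 8 (not isolated)
Conditions: 7 (1.2 equiv), NaH (1.15 equiv), THF, 0 °C; then 6, THF, 0 °C to rt
Reagents that add atoms: none
Why: Nucleophilic substitution of an α-bromo boronic ester by an oxygen nucleophile (Matteson substitution), in which the aryloxide binds to boron and shifts to carbon as bromide leaves, should invert C8 from the (1R)-bromide to the (1S)-aryl ether; the neighbouring boron and the good leaving group should make the displacement fast enough for a 2,6-disubstituted phenoxide, and the sparingly soluble NaBr leaves little bromide in THF to epimerise unreacted 6.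

Step 4
Reactants: 10 5-bromo-1,2,3-trimethoxybenzene
Product: 11 3,4,5-trimethoxyphenylmagnesium bromide (THF solution, titrated and used as such)
Conditions: Mg turnings, iodine (trace), THF, 40 °C
Reagents that add atoms: magnesium [Mg]
Why: Grignard formation by insertion of Mg into the aryl C–Br bond is routine for methoxy-substituted bromoarenes and creates no stereocentre.

Step 5
Reactants: 9 (4S,5S)-4,5-dicyclohexyl-2-[(1S)-1-[2,6-dimethoxy-4-((E)-prop-1-enyl)phenoxy]ethyl]-1,3,2-dioxaborolane; 12 dichloromethane; 11 3,4,5-trimethoxyphenylmagnesium bromide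
Product: 15 (4S,5S)-4,5-dicyclohexyl-2-[(1R,2R)-2-[2,6-dimethoxy-4-((E)-prop-1-enyl)phenoxy]-1-(3,4,5-trimethoxyphenyl)propyl]-1,3,2-dioxaborolane, via dichloromethyllithium 13 (not isolated), via alpha-chloro boronic ester 14 (not isolated)
Conditions: 12, n-BuLi, THF, −100 °C; add 9; ZnCl2 (1.0 equiv), −100 °C to rt; then −78 °C, 11 (3.2 equiv), to rt
Reagents that add atoms: none
Why: Dichloromethyllithium 13 adds to the boron of 9 to give a tetracoordinate borate, and ZnCl2 then triggers a 1,2-shift of C8 from boron to the carbenoid carbon with retention at C8 and loss of one chloride, which forms the C7–C8 bond and gives chloride 14; Grignard reagent 11 next adds to boron and ring B shifts to C7 with inversion while the second chloride leaves, which forms the C7–ring B bond and leaves boron on C7 as the place of the later acetoxy oxygen. The closest known reaction type is the Matteson homologation of α-alkoxy boronic esters of C2-symmetric diols followed by Grignard substitution of the α-chloro boronic ester, the sequence used iteratively with α-benzyloxy boronic esters in polyol and carbohydrate synthesis. No ring is closed; two skeletal bonds and one stereocentre are made. The new stereocentre C7 is controlled by the (S,S)-diol on boron, which decides which of the two diastereotopic chlorides is displaced in the first shift (the (1R)-chloride in 14, in line with the empirical sense of induction under which the (R,R)-diol leads to (S)-α-chloro boronic esters), and by the stereospecific inversion of the aryl shift, so that C7 ends as (R) with boron where the oxygen must stand, while C8 keeps its configuration because a migrating carbon retains. The step needs a clean choice between the two chlorides and an aryl shift that is faster than β-elimination of the ring A aryloxide from the borate; the first is secured by the C2-symmetric diol together with ZnCl2, which also removes free chloride that would epimerise 14, and the second by the chloride α to boron being by far the better leaving group, by the low temperature, and by a Grignard charge of which about two equivalents are taken up by ZnCl2 as the diarylzinc so that only a slight excess meets boron. The E-propenyl group and the aryl methyl ethers should not react with the carbenoid at −100 °C or with the Grignard reagent.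

Step 6
Reactants: 15 (4S,5S)-4,5-dicyclohexyl-2-[(1R,2R)-2-[2,6-dimethoxy-4-((E)-prop-1-enyl)phenoxy]-1-(3,4,5-trimethoxyphenyl)propyl]-1,3,2-dioxaborolane
Product: 16 (1R,2R)-2-[2,6-dimethoxy-4-((E)-prop-1-enyl)phenoxy]-1-(3,4,5-trimethoxyphenyl)propan-1-ol
Conditions: 30% aq H2O2, NaOH (2 M, 2 equiv), THF, 0 °C to rt
Reagents that add atoms: hydrogen peroxide OO
Why: Alkaline peroxide oxidation of a boronic ester: hydroperoxide adds to boron and C7 migrates from boron to oxygen with retention, so the (7R) alcohol should result, the electron-rich propenyl group being inert to nucleophilic peroxide and diol 2 being recovered.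

Step 7
Reactants: 16 (1R,2R)-2-[2,6-dimethoxy-4-((E)-prop-1-enyl)phenoxy]-1-(3,4,5-trimethoxyphenyl)propan-1-ol
Product: 17 (1R,2R)-2-[2,6-dimethoxy-4-((E)-prop-1-enyl)phenoxy]-1-(3,4,5-trimethoxyphenyl)propyl acetate
Conditions: Ac2O, pyridine, 4-(dimethylamino)pyridine (cat.), CH2Cl2, 0 °C to rt
Reagents that add atoms: acetic anhydride CC(=O)OC(C)=O
Why: Amine-catalysed O-acylation of the secondary benzylic alcohol breaks only the O–H bond, so both stereocentres are kept and the target acetate should form under non-acidic conditions.

**Compound list**

1 | methylboronic acid | CB(O)O | starting material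
2 | (1S,2S)-1,2-dicyclohexylethane-1,2-diol | O[C@@H](C1CCCCC1)[C@@H](O)C1CCCCC1 | starting material
3 | (4S,5S)-4,5-dicyclohexyl-2-methyl-1,3,2-dioxaborolane | CB1O[C@@H](C2CCCCC2)[C@H](C2CCCCC2)O1 | intermediate
4 | dibromomethane | BrCBr | starting material
5 | dibromomethyllithium | [Li]C(Br)Br | intermediate
6 | (4S,5S)-2-[(1R)-1-bromoethyl]-4,5-dicyclohexyl-1,3,2-dioxaborolane | C[C@H](Br)B1O[C@@H](C2CCCCC2)[C@H](C2CCCCC2)O1 | intermediate
7 | (E)-2,6-dimethoxy-4-(prop-1-enyl)phenol | C/C=C/c1cc(OC)c(O)c(OC)c1 | starting material
8 | sodium (E)-2,6-dimethoxy-4-(prop-1-enyl)phenolate | C/C=C/c1cc(OC)c([O-])c(OC)c1.[Na+] | intermediate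
9 | (4S,5S)-4,5-dicyclohexyl-2-[(1S)-1-[2,6-dimethoxy-4-((E)-prop-1-enyl)phenoxy]ethyl]-1,3,2-dioxaborolane | C/C=C/c1cc(OC)c(O[C@H](C)B2O[C@@H](C3CCCCC3)[C@H](C3CCCCC3)O2)c(OC)c1 | intermediate
10 | 5-bromo-1,2,3-trimethoxybenzene | COc1cc(Br)cc(OC)c1OC | starting material
11 | 3,4,5-trimethoxyphenylmagnesium bromide | COc1cc([Mg]Br)cc(OC)c1OC | intermediate
12 | dichloromethane | ClCCl | starting material
13 | dichloromethyllithium | [Li]C(Cl)Cl | intermediate
14 | (4S,5S)-2-[(1R,2R)-1-chloro-2-[2,6-dimethoxy-4-((E)-prop-1-enyl)phenoxy]propyl]-4,5-dicyclohexyl-1,3,2-dioxaborolane | C/C=C/c1cc(OC)c(O[C@H](C)[C@H](Cl)B2O[C@@H](C3CCCCC3)[C@H](C3CCCCC3)O2)c(OC)c1 | intermediate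
15 | (4S,5S)-4,5-dicyclohexyl-2-[(1R,2R)-2-[2,6-dimethoxy-4-((E)-prop-1-enyl)phenoxy]-1-(3,4,5-trimethoxyphenyl)propyl]-1,3,2-dioxaborolane | C/C=C/c1cc(OC)c(O[C@H](C)[C@H](B2O[C@@H](C3CCCCC3)[C@H](C3CCCCC3)O2)c2cc(OC)c(OC)c(OC)c2)c(OC)c1 | intermediate
16 | (1R,2R)-2-[2,6-dimethoxy-4-((E)-prop-1-enyl)phenoxy]-1-(3,4,5-trimethoxyphenyl)propan-1-ol | C/C=C/c1cc(OC)c(O[C@H](C)[C@H](O)c2cc(OC)c(OC)c(OC)c2)c(OC)c1 | intermediate
17 | (1R,2R)-2-[2,6-dimethoxy-4-((E)-prop-1-enyl)phenoxy]-1-(3,4,5-trimethoxyphenyl)propyl acetate | C/C=C/c1cc(OC)c(O[C@H](C)[C@H](OC(C)=O)c2cc(OC)c(OC)c(OC)c2)c(OC)c1 | target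

**Totals**

Total step count: 7. Longest linear sequence: 6 steps (steps 1, 2, 3, 5, 6, 7); step 4 is a one-step side branch.

**Steps most likely to fail**

Step 5. The ring A aryloxide may be lost by β-elimination from the tetracoordinate borate that forms when the Grignard reagent adds to boron. The aryl group may also pass incompletely from magnesium to boron while zinc is present, and poor discrimination between the two chlorides would lower the threo ratio. The fallback keeps the carbenoid insertion but makes the C7–ring B bond by carbonyl addition, so that the slow aryl shift is avoided and the chloride configuration no longer matters; it sets out from 9 and comes back at alcohol 16. Boronic ester 9 is homologated with 13 (from 12 and n-BuLi, THF, −100 °C) and ZnCl2 as in the first half of step 5, and chloride 14 is isolated after aqueous work-up. Oxidation of 14 with 30% aq H2O2 and NaHCO3 in THF/H2O at 0 °C exchanges boron for oxygen; the resulting chlorohydrin loses HCl and should give (2R)-2-[2,6-dimethoxy-4-((E)-prop-1-enyl)phenoxy]propanal F1, with release of diol 2. Addition of 11 to freshly prepared F1 in Et2O/THF at −78 °C with MgBr2, under chelation of magnesium between the carbonyl and ether oxygens (Cram-chelate model), should favour the threo alcohol 16, the erythro isomer being removed by chromatography. The route then continues with step 7.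

Step 3. Substitution by the hindered 2,6-disubstituted aryloxide may be slow; during that time bromide can exchange with the α-bromo boronic ester and erode the configuration at C8, or the aryloxide can act as a base and dehydrobrominate 6. The fallback takes C8 from the chiral pool and forms the aryl ether on a carbon that carries no boron; it sets out from phenol 7 and comes back at alcohol 16. Mitsunobu reaction of 7 with ethyl (S)-lactate (PPh3, diisopropyl azodicarboxylate, THF, 0 °C to rt) inverts the lactate centre and should give ethyl (2R)-2-[2,6-dimethoxy-4-((E)-prop-1-enyl)phenoxy]propanoate F2. Reduction with iBu2AlH in toluene at −78 °C should stop at (2R)-2-[2,6-dimethoxy-4-((E)-prop-1-enyl)phenoxy]propanal F1, the aldehyde of the fallback for step 5. It is taken on to 16 with 11 and MgBr2 as described there, and the route continues with step 7.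

Step 6. Attack of hydroperoxide on the hindered boron may be slow, which leaves time for base-induced β-elimination of the aryloxide from the hydroxy- or hydroperoxy-borate. The fallback removes the bulky diol before the oxidation; it sets out from 15 and comes back at 16. Treatment of 15 with KHF2 in MeOH/H2O at rt should give potassium trifluoro[(1R,2R)-2-[2,6-dimethoxy-4-((E)-prop-1-enyl)phenoxy]-1-(3,4,5-trimethoxyphenyl)propyl]borate F3 with release of diol 2. Hydrolysis on silica gel in wet ethyl acetate should give [(1R,2R)-2-[2,6-dimethoxy-4-((E)-prop-1-enyl)phenoxy]-1-(3,4,5-trimethoxyphenyl)propyl]boronic acid F4. This unhindered boronic acid should be oxidised by H2O2 in a NaH2PO4/Na2HPO4 buffer of pH 7 (THF, 0 °C) with retention to 16, without strong base.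

**Further compounds**

F1 | step 5 | (2R)-2-[2,6-dimethoxy-4-((E)-prop-1-enyl)phenoxy]propanal | C/C=C/c1cc(OC)c(O[C@H](C)C=O)c(OC)c1
F2 | step 3 | ethyl (2R)-2-[2,6-dimethoxy-4-((E)-prop-1-enyl)phenoxy]propanoate | C/C=C/c1cc(OC)c(O[C@H](C)C(=O)OCC)c(OC)c1
F3 | step 6 | potassium trifluoro[(1R,2R)-2-[2,6-dimethoxy-4-((E)-prop-1-enyl)phenoxy]-1-(3,4,5-trimethoxyphenyl)propyl]borate | C/C=C/c1cc(OC)c(O[C@H](C)[C@H]([B-](F)(F)F)c2cc(OC)c(OC)c(OC)c2)c(OC)c1.[K+]
F4 | step 6 | [(1R,2R)-2-[2,6-dimethoxy-4-((E)-prop-1-enyl)phenoxy]-1-(3,4,5-trimethoxyphenyl)propyl]boronic acid | C/C=C/c1cc(OC)c(O[C@H](C)[C@H](B(O)O)c2cc(OC)c(OC)c(OC)c2)c(OC)c1
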